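Start from amounts: turn each reading into mM of target, so that flasks with different solid charges can be compared.

| flask | solid substrate | partner | remark | time |
|---|---|---|---|---|
| birch | 10 mM | 11 mM (in portions, 3) | run made earlier; portions every 8.0 min |  |
| oak | 10 mM | 28 mM (in portions, 3) | run made earlier; portions every 8.0 min |  |
| elm | 10 mM | 44 mM (in portions, 3) | run made earlier; portions every 8.0 min |  |
| larch | 8 mM | 13 mM (in portions, 3) | run made earlier; portions every 8.0 min |  |
| spring | 5.0 mM | 13.0 mM (in portions, 3) | the portions of partner follow each other after 8.0 min, the first at the start | 30 min |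
| midnight | 10 mM | 50.0 mM (in portions, 3) | the portions of partner follow each other after 8.0 min, the first at the start | 30 min |
| noon | 5.0 mM | 50.0 mM (in portions, 3) | the portions of partner follow each other after 8.0 min, the first at the start | 30 min |
| summer | 10 mM | 13.0 mM (in portions, 3) | the portions of partner follow each other after 8.0 min, the first at the start | 30 min |

| run | time / min | target / % |
|---|---|---|
| birch | 2.50 | 3 |
| birch | 8.00 | 9 |
| birch | 15.0 | 22 |
| birch | 20.0 | 30 |
| birch | 30.0 | 36 |
| oak | 2.50 | 3 |
| oak | 8.00 | 17 |
| oak | 15.0 | 36 |
| oak | 20.0 | 52 |
| oak | 30.0 | 61 |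
| elm | 2.50 | 5 |
| elm | 8.00 | 20 |
| elm | 15.0 | 39 |
| elm | 20.0 | 55 |
| elm | 30.0 | 63 |
| larch | 2.50 | 1 |
| larch | 8.00 | 11 |
| larch | 15.0 | 30 |
| larch | 20.0 | 45 |
| larch | 30.0 | 47 |

(scatter of a reading: 1.5 percentage points)

- at the start none of the solid substrate is in solution
- what has only dissolved of solid substrate counts as not reacted
- a reading or a percentage of target counts all its forms, free or not

- all flasks from highest to lowest amount of target, in percent of the solid substrate charged, at 30 min (spring / midnight / noon / summer)
- the amount of target, in percent of the solid substrate charged of the flask you put first, at 30 min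
- the amount of target, in percent of the solid substrate charged of the flask you put last, at 30 min

Elm gains target from 20% to 55% between 8.00 min and 20.0 min, a mean slope of 0.292 mM min⁻¹. Call this f, the feed rate, the mM of target gained per minute on the zero-order stretch of a partner-rich run. Check what the mean costs: the line gives 40.4% at 15.0 min, a miss of 1.4 percentage points against a scatter of 1.5 points. Oak, with less partner, reads 0.292 mM min⁻¹, the same slope.

Next, f times 30.0 min gives 8.76 mM, more than the 6.30 mM elm reads, so elm leaves the line. Read its end as a share φ = 63.0% of the charge. Birch and larch end lower, with a mean yield y = 0.308, the ratio of final target to partner charged. Take the lower ceiling for summer: y times 13.0 mM is 4.01 mM, or 40.1%, less than φ.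

The weak link is φ, read at one solid charge. Reforge it: elm's 6.30 mM exceeds noon's whole charge of 5.0 mM, so carry a share and not an amount. Commit to 63.0% for midnight, noon and spring, ranked in that order though the reckoning cannot part them, then summer.

The forecast says noon > midnight > spring > summer, with 85% (68% to 97%) first and 41% (36% to 46%) last, holding that “Noon has only 5 mM solid, so it sits below that ceiling”.

The flasks give midnight > noon > spring > summer: midnight 61.3%, noon 54.9%, spring 52.5%, summer 41.2%.

    target ⇌ isomer of the product (K = 0.800, k = 0.160 min⁻¹)
    partner ⇌ dormant form (K = 1.10, k = 1.00 min⁻¹)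
    solid product ⇌ target, rate k3*(cs3 - [target]) while solid is left; crystals form when [target] > cs3 (solubility = 4.70 mM, k = 5.10 min⁻¹)
    dissolved substrate + target → side product (k = 2.60 L mol⁻¹ min⁻¹)
    partner → decomposed reagent (k = 0.0980 min⁻¹)
    dissolved substrate + partner → target (k = 90.0 L mol⁻¹ min⁻¹)
    solid substrate ⇌ dissolved substrate, rate k7*(cs7 - [dissolved substrate]) while solid is left; crystals form when [dissolved substrate] > cs7 (solubility = 7.40 mM, k = 0.0710 min⁻¹)

Noon ends 8.1 points below my share. In midnight, f predicts 46.7% at 16.0 min, and the flask holds 43.3% of target. Now take the neighbour of midnight charged with 25 mM of solid substrate: f times 30 min gives 8.76 mM, or 35.0% of its charge, below φ. That flask gives 38.1% of target, with 42.3% of its charge still solid.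

The numbers in the tables were computed for an exercise.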